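**Plan**

- Retrosynthesis: (1) the two acetates and both CH2O carbons go back to the gem-diester of a hydroxymalonate. (2) The ring bond between the CH(OH) carbon and the adjacent ring CH that carries C(CH3)=CH2 is cut by a retro-ene reaction. The ring homoallylic alcohol HO–CH–CH–C(CH3)=CH2 of the cyclohexane is the isopulegol pattern, and it opens to an aldehyde with a 2-methylprop-1-enyl group on the quaternary carbon.
- (3) The bond from the aldehyde α-carbon to C(OH)(CO2Et)2 is cut by retro-aldol to diethyl ketomalonate. (4) The bond from the quaternary carbon to the 2-methylprop-1-enyl group is cut by retro-SN2' of an E-allylic phosphate, which also accounts for the vinyl group. (5) The allylic alcohol goes back to hex-5-yn-1-ol, Me3Al and formaldehyde.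
- Forward: the chain is built linearly (alkyne → E-allylic phosphate → quaternary carbon → aldehyde → aldol adduct). The only ring is closed in step 8. Ester reduction and acetylation of the two primary alcohols finish the synthesis.
- Stereochemistry: the quaternary carbon comes from NHC–Cu-catalysed allylic substitution (step 4) and the aldehyde α-carbon from L-proline enamine catalysis (step 7). The CH–OH and CH–isopropenyl ring stereocentres are set together in the ene step, relayed from the α-carbon through a chair transition state with the three contiguous substituents equatorial and the methyl of the quaternary carbon axial.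

Key step: step 8

Assumption: the chiral NHC ligand of step 4 is used as the antipode that delivers the alkenyl group to the face giving the (S)-configured quaternary carbon; L-proline is expected to give the (S)-α-carbon in step 7 through the usual hydrogen-bonded enamine transition state.

**Route**

Step 1
Reactants: 1 hex-5-yn-1-ol
Product: 2 tert-butyl(hex-5-yn-1-yloxy)dimethylsilane
Conditions: TBSCl, imidazole, CH2Cl2, 0 °C → rt
Reagents that add atoms: tert-butyldimethylsilyl chloride CC(C)(C)[Si](C)(C)Cl
Why: Silyl ether formation on a primary alcohol; the TBS ether masks the future aldehyde carbon during the organoaluminium and organocopper steps.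

Step 2
Reactants: 2 tert-butyl(hex-5-yn-1-yloxy)dimethylsilane
Product: 4 (E)-7-[(tert-butyldimethylsilyl)oxy]-3-methylhept-2-en-1-ol, via alkenyldimethylalane 3 (not isolated)
Conditions: Me3Al, Cp2ZrCl2 (20 mol %), CH2Cl2, 0 °C → rt; then (CH2O)n, THF, 0 °C → rt; aq. Rochelle salt
Reagents that add atoms: trimethylaluminium C[Al](C)C; formaldehyde (as paraformaldehyde) C=O
Why: Zr-catalysed methylalumination of the terminal alkyne is a syn addition with methyl going to the internal carbon, which fixes the E geometry, and trapping of the alkenylalane with formaldehyde should give the allylic alcohol.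

Step 3
Reactants: 4 (E)-7-[(tert-butyldimethylsilyl)oxy]-3-methylhept-2-en-1-ol
Product: 5 (E)-7-[(tert-butyldimethylsilyl)oxy]-3-methylhept-2-en-1-yl diethyl phosphate
Conditions: ClP(O)(OEt)2, Et3N, DMAP (cat.), CH2Cl2, 0 °C
Reagents that add atoms: diethyl chlorophosphate CCOP(=O)(Cl)OCC
Why: Phosphorylation of the primary allylic alcohol installs the leaving group needed for Cu-catalysed SN2' substitution.

Step 4
Reactants: 5 (E)-7-[(tert-butyldimethylsilyl)oxy]-3-methylhept-2-en-1-yl diethyl phosphate; 6 4,4,5,5-tetramethyl-2-(2-methylprop-1-en-1-yl)-1,3,2-dioxaborolane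
Product: 7 tert-butyl{[(5S)-5-ethenyl-5,7-dimethyloct-6-en-1-yl]oxy}dimethylsilane
Conditions: CuCl (5 mol %), chiral sulfonate-bridged imidazolinium salt (5.5 mol %), NaOMe (1.5 equiv), THF, rt
Reagents that add atoms: none
Why: NHC–Cu-catalysed enantioselective allylic substitution, in which the alkenylcopper formed by B-to-Cu transmetalation should add SN2' to the methyl-bearing carbon of the E-trisubstituted allylic phosphate, creating the quaternary stereocentre and the vinyl group at once with the face chosen by the chiral sulfonate-bridged NHC–Cu complex.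

Step 5
Reactants: 7 tert-butyl{[(5S)-5-ethenyl-5,7-dimethyloct-6-en-1-yl]oxy}dimethylsilane
Product: 8 (5S)-5-ethenyl-5,7-dimethyloct-6-en-1-ol
Conditions: TBAF, THF, 0 °C → rt
Reagents that add atoms: none
Why: Fluoride-induced desilylation, which leaves the three alkenes and the quaternary stereocentre untouched.

Step 6
Reactants: 8 (5S)-5-ethenyl-5,7-dimethyloct-6-en-1-ol
Product: 9 (5S)-5-ethenyl-5,7-dimethyloct-6-enal
Conditions: TEMPO (10 mol %), PhI(OAc)2, CH2Cl2, rt
Reagents that add atoms: none
Why: Oxoammonium (TEMPO) oxidation of a primary alcohol stops at the aldehyde and does not attack the alkenes.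

Step 7
Reactants: 9 (5S)-5-ethenyl-5,7-dimethyloct-6-enal; 10 diethyl 2-oxopropanedioate (diethyl ketomalonate)
Product: 11 diethyl 2-[(2S,5S)-5-ethenyl-5,7-dimethyl-1-oxooct-6-en-2-yl]-2-hydroxypropanedioate
Conditions: L-proline (30 mol %), CH2Cl2, rt
Reagents that add atoms: none
Why: Proline-catalysed direct cross-aldol (enamine catalysis) of an aldehyde donor with the non-enolisable, highly electrophilic ketomalonate, in which the anti-E-enamine should attack the ketone hydrogen-bonded to the carboxylic acid of L-proline and so set the (S)-α-carbon, while the α-branched product does not re-enter the enamine cycle.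

Step 8
Reactants: 11 diethyl 2-[(2S,5S)-5-ethenyl-5,7-dimethyl-1-oxooct-6-en-2-yl]-2-hydroxypropanedioate
Product: 12 diethyl 2-[(1R,2R,3S,4S)-4-ethenyl-2-hydroxy-4-methyl-3-(prop-1-en-2-yl)cyclohexyl]-2-hydroxypropanedioate
Conditions: ZnBr2 (2.5 equiv), CH2Cl2, 0 °C → rt
Reagents that add atoms: none
Why: ZnBr2 binds the aldehyde (with the neighbouring tertiary hydroxyl in a six-membered chelate) and should trigger a concerted, asynchronous intramolecular carbonyl-ene reaction: the aldehyde carbon bonds to the less substituted carbon of the 2-methylprop-1-enyl group while a hydrogen of one of its methyl groups passes to the carbonyl oxygen, so that the ring, the secondary alcohol and the isopropenyl group arise together. The closest known reaction type is the Lewis-acid-promoted type I carbonyl-ene cyclisation of citronellal to isopulegol. The six-membered ring closes in a 6-exo-trig mode with respect to the alkene (the attacked alkene carbon becomes a ring member, the carbon bearing the two methyl groups stays outside), and the carbonyl oxygen is likewise exocyclic. The chair transition state is anchored by the bulky C(OH)(CO2Et)2 group on the α-carbon, which sits equatorial and thereby places the methyl of the quaternary carbon axial and its vinyl group equatorial; the zinc-bound oxygen then goes equatorial to avoid a 1,3-diaxial contact with that axial methyl (this sets the carbinol carbon, OH trans to the malonate-bearing carbon), and the alkene goes equatorial to avoid the axial hydrogens (this sets the isopropenyl-bearing carbon, trans to OH). The step needs chemoselectivity for the trisubstituted alkene over the vinyl group and diastereoselectivity for the all-equatorial isomer; the first is secured because the vinyl group is less nucleophilic and has no allylic hydrogen (its allylic carbon is quaternary), the second by the preset α-stereocentre and the axial methyl group.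

Step 9
Reactants: 12 diethyl 2-[(1R,2R,3S,4S)-4-ethenyl-2-hydroxy-4-methyl-3-(prop-1-en-2-yl)cyclohexyl]-2-hydroxypropanedioate
Product: 13 2-[(1R,2R,3S,4S)-4-ethenyl-2-hydroxy-4-methyl-3-(prop-1-en-2-yl)cyclohexyl]propane-1,2,3-triol
Conditions: LiAlH4, THF, 0 °C → rt; aq. NaOH work-up
Reagents that add atoms: none
Why: Hydride reduction of both esters to primary alcohols; no stereocentre is epimerisable and the carbon bearing the two new CH2OH groups is not stereogenic.

Step 10
Reactants: 13 2-[(1R,2R,3S,4S)-4-ethenyl-2-hydroxy-4-methyl-3-(prop-1-en-2-yl)cyclohexyl]propane-1,2,3-triol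
Product: 14 2-[(1R,2R,3S,4S)-4-ethenyl-2-hydroxy-4-methyl-3-(prop-1-en-2-yl)cyclohexyl]-2-hydroxypropane-1,3-diyl diacetate
Conditions: Ac2O (2.2 equiv), pyridine, CH2Cl2, −20 → 0 °C
Reagents that add atoms: acetic anhydride CC(=O)OC(C)=O
Why: Kinetic acylation without DMAP should acetylate the two primary hydroxyls and spare the hindered secondary ring hydroxyl (flanked by two branched carbons) and the tertiary hydroxyl.

**Compound list**

1 | hex-5-yn-1-ol | C#CCCCCO | starting material
2 | tert-butyl(hex-5-yn-1-yloxy)dimethylsilane | C#CCCCCO[Si](C)(C)C(C)(C)C | intermediate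
3 | {(1E)-6-[(tert-butyldimethylsilyl)oxy]-2-methylhex-1-en-1-yl}dimethylalumane | C[Al](C)/C=C(\C)CCCCO[Si](C)(C)C(C)(C)C | intermediate
4 | (E)-7-[(tert-butyldimethylsilyl)oxy]-3-methylhept-2-en-1-ol | OC/C=C(\C)CCCCO[Si](C)(C)C(C)(C)C | intermediate
5 | (E)-7-[(tert-butyldimethylsilyl)oxy]-3-methylhept-2-en-1-yl diethyl phosphate | CCOP(=O)(OCC)OC/C=C(\C)CCCCO[Si](C)(C)C(C)(C)C | intermediate
6 | 4,4,5,5-tetramethyl-2-(2-methylprop-1-en-1-yl)-1,3,2-dioxaborolane | CC(C)=CB1OC(C)(C)C(C)(C)O1 | starting material
7 | tert-butyl{[(5S)-5-ethenyl-5,7-dimethyloct-6-en-1-yl]oxy}dimethylsilane | C=C[C@](C=C(C)C)(C)CCCCO[Si](C)(C)C(C)(C)C | intermediate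
8 | (5S)-5-ethenyl-5,7-dimethyloct-6-en-1-ol | C=C[C@](C=C(C)C)(C)CCCCO | intermediate
9 | (5S)-5-ethenyl-5,7-dimethyloct-6-enal | C=C[C@](C=C(C)C)(C)CCCC=O | intermediate
10 | diethyl 2-oxopropanedioate | CCOC(=O)C(=O)C(=O)OCC | starting material
11 | diethyl 2-[(2S,5S)-5-ethenyl-5,7-dimethyl-1-oxooct-6-en-2-yl]-2-hydroxypropanedioate | C=C[C@](C=C(C)C)(C)CC[C@@H](C(O)(C(=O)OCC)C(=O)OCC)C=O | intermediate
12 | diethyl 2-[(1R,2R,3S,4S)-4-ethenyl-2-hydroxy-4-methyl-3-(prop-1-en-2-yl)cyclohexyl]-2-hydroxypropanedioate | C=C[C@]1(C)CC[C@@H](C(O)(C(=O)OCC)C(=O)OCC)[C@H](O)[C@H]1C(=C)C | intermediate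
13 | 2-[(1R,2R,3S,4S)-4-ethenyl-2-hydroxy-4-methyl-3-(prop-1-en-2-yl)cyclohexyl]propane-1,2,3-triol | C=C[C@]1(C)CC[C@@H](C(O)(CO)CO)[C@H](O)[C@H]1C(=C)C | intermediate
14 | 2-[(1R,2R,3S,4S)-4-ethenyl-2-hydroxy-4-methyl-3-(prop-1-en-2-yl)cyclohexyl]-2-hydroxypropane-1,3-diyl diacetate | C=C[C@]1(C)CC[C@@H](C(O)(COC(C)=O)COC(C)=O)[C@H](O)[C@H]1C(=C)C | target

Total step count: 10. Longest linear sequence: 10 steps (from 1).

**Steps most likely to fail**

Step 4. Transmetalation of the β,β-disubstituted alkenylboronate may be slow, and the SN2'/SN2 ratio or the facial discrimination at the forming quaternary carbon may be poor. The fallback sets out from 4 and makes the quaternary carbon by stereospecific rearrangement instead of catalytic substitution.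
- Sharpless asymmetric epoxidation of 4 [Ti(OiPr)4, L-(+)-diethyl tartrate, t-BuOOH, 4 Å MS, CH2Cl2, −20 °C] should give epoxy alcohol F1.
- TESCl/imidazole gives epoxy triethylsilyl ether F2.
- Organoaluminium-promoted epoxy silyl ether rearrangement [methylaluminium bis(4-bromo-2,6-di-tert-butylphenoxide), CH2Cl2, −78 °C] opens the epoxide at the tertiary carbon, and the siloxymethyl group migrates there with inversion to give α-quaternary aldehyde F3.
- Wittig olefination with isopropylidenetriphenylphosphorane gives alkene F4.
- PPTS/MeOH removes the triethylsilyl group in the presence of the TBS ether to give neopentyl alcohol F5.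
- Dess–Martin oxidation gives aldehyde F6.
- Methylenation with Ph3P=CH2 gives 7, where the route is rejoined.

Step 8. The α-hydroxy-malonate may hold the Lewis acid in a chelate away from the aldehyde, so that closure at the hindered alkene carbon is slow and retro-aldol cleavage or halide capture of the developing tertiary cation competes. The fallback sets out from 11, removes the gem-diester before ring closure and makes the ene reaction the last step.
- HC(OMe)3, PPTS, MeOH gives dimethyl acetal F7.
- LiAlH4 gives triol acetal F8.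
- Ac2O/pyridine acetylates the two primary hydroxyls (no secondary hydroxyl is present at this stage) to give diacetate acetal F9.
- PPTS in wet acetone frees aldehyde diacetate F10.
- Ene cyclisation of F10 (ZnBr2 or Me2AlCl, CH2Cl2) through the same chair should give 14 directly, where the route is rejoined.

Step 7. Enantiofacial control in the enamine addition may be incomplete, and self-aldol of 9 may compete at the slow turnover expected for a long-chain aldehyde. The fallback sets out from 9 and replaces enamine catalysis by chiral Lewis-acid catalysis of a preformed enol silane.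
- TMSCl, Et3N, DMF gives Z-enol silane F11.
- Mukaiyama aldol addition to 10, bound two-point to a Cu(II)–bis(oxazoline) complex (10 mol %, Et2O, −78 °C, ligand antipode chosen for the S α-carbon), gives silyl ether F12.
- Citric acid in MeOH cleaves the silyl ether to 11, where the route is rejoined.

**Further compounds**

F1 | step 4 | [(2S,3S)-3-{4-[(tert-butyldimethylsilyl)oxy]butyl}-3-methyloxiran-2-yl]methanol | OC[C@@H]1O[C@@]1(C)CCCCO[Si](C)(C)C(C)(C)C
F2 | step 4 | tert-butyldimethyl{4-[(2S,3S)-2-methyl-3-{[(triethylsilyl)oxy]methyl}oxiran-2-yl]butoxy}silane | CC[Si](CC)(CC)OC[C@@H]1O[C@@]1(C)CCCCO[Si](C)(C)C(C)(C)C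
F3 | step 4 | (2S)-6-[(tert-butyldimethylsilyl)oxy]-2-methyl-2-{[(triethylsilyl)oxy]methyl}hexanal | CC[Si](CC)(CC)OC[C@](C=O)(C)CCCCO[Si](C)(C)C(C)(C)C
F4 | step 4 | tert-butyldimethyl{[(5R)-5,7-dimethyl-5-{[(triethylsilyl)oxy]methyl}oct-6-en-1-yl]oxy}silane | CC[Si](CC)(CC)OC[C@](C=C(C)C)(C)CCCCO[Si](C)(C)C(C)(C)C
F5 | step 4 | (2R)-6-[(tert-butyldimethylsilyl)oxy]-2-methyl-2-(2-methylprop-1-en-1-yl)hexan-1-ol | OC[C@](C=C(C)C)(C)CCCCO[Si](C)(C)C(C)(C)C
F6 | step 4 | (2R)-6-[(tert-butyldimethylsilyl)oxy]-2-methyl-2-(2-methylprop-1-en-1-yl)hexanal | O=C[C@](C=C(C)C)(C)CCCCO[Si](C)(C)C(C)(C)C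
F7 | step 8 | diethyl 2-[(2S,5S)-5-ethenyl-1,1-dimethoxy-5,7-dimethyloct-6-en-2-yl]-2-hydroxypropanedioate | C=C[C@](C=C(C)C)(C)CC[C@@H](C(O)(C(=O)OCC)C(=O)OCC)C(OC)OC
F8 | step 8 | 2-[(2S,5S)-5-ethenyl-1,1-dimethoxy-5,7-dimethyloct-6-en-2-yl]propane-1,2,3-triol | C=C[C@](C=C(C)C)(C)CC[C@@H](C(O)(CO)CO)C(OC)OC
F9 | step 8 | 2-[(2S,5S)-5-ethenyl-1,1-dimethoxy-5,7-dimethyloct-6-en-2-yl]-2-hydroxypropane-1,3-diyl diacetate | C=C[C@](C=C(C)C)(C)CC[C@@H](C(O)(COC(C)=O)COC(C)=O)C(OC)OC
F10 | step 8 | 2-[(2S,5S)-5-ethenyl-5,7-dimethyl-1-oxooct-6-en-2-yl]-2-hydroxypropane-1,3-diyl diacetate | C=C[C@](C=C(C)C)(C)CC[C@@H](C(O)(COC(C)=O)COC(C)=O)C=O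
F11 | step 7 | trimethyl{[(1Z,5S)-5-ethenyl-5,7-dimethylocta-1,6-dien-1-yl]oxy}silane | C=C[C@](C=C(C)C)(C)CC/C=C\O[Si](C)(C)C
F12 | step 7 | diethyl 2-[(2S,5S)-5-ethenyl-5,7-dimethyl-1-oxooct-6-en-2-yl]-2-[(trimethylsilyl)oxy]propanedioate | C=C[C@](C=C(C)C)(C)CC[C@@H](C(O[Si](C)(C)C)(C(=O)OCC)C(=O)OCC)C=O
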